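**Retrosynthetic overview**
1. The target is (2S)-eriodictyol joined through C5' of ring B to C8'' of luteolin. Ring A of the flavanone is a phloroglucinol ring. Its two carbons ortho to O1 (the future C4a and C8) are equivalent and each is activated by three oxygen donors. The C4–C4a bond can therefore be made last, by acylation from a 3-aryl-3-aryloxypropanoic acid, without touching C2 or the C2–O1 bond.
2. O1–C2 is cut next. It comes from Mitsunobu inversion of an (R)-benzylic β-hydroxy ester with 3,5-bis(benzyloxy)phenol. The carbinol comes from asymmetric transfer hydrogenation of a β-keto ester, which is made by two-carbon homologation of a biaryl aldehyde.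
3. C5'–C8'' is cut by Suzuki–Miyaura coupling of 8-iodo-tetra-O-benzylluteolin with the boronate of protected 3-bromo-4,5-dihydroxybenzaldehyde.
4. The ring B oxygens are MOM ethers during the basic coupling. They are then changed to benzyl carbonates, which are electron-poor for the Mitsunobu and acylation steps and leave together with the benzyl ethers in one neutral hydrogenolysis.
5. Ring order: the luteolin rings and rings A and B are bought. Ring C of the flavanone is the only ring built, and it is closed in the penultimate step.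

Key step: step 12

Remark: the C5'–C8'' axis carries three ortho substituents and the target shows no axial descriptor. It is taken to equilibrate at room temperature, so chiral intermediates may show rotamer sets but count as single stereoisomers.

**Route**

Step 1
Reactants: 1 luteolin
Product: 2 5,7,3',4'-tetra-O-benzylluteolin
Conditions: BnBr (6 equiv), K2CO3 (8 equiv), DMF, 70 °C
Reagents that add atoms: benzyl bromide, BrCc1ccccc1
Why: Williamson etherification of all four phenols; the hydrogen-bonded 5-OH reacts last and is forced by excess reagent and heat, and capping it is what later steers iodination to C8.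

Step 2
Reactants: 2 5,7,3',4'-tetra-O-benzylluteolin
Product: 3 8-iodo-5,7,3',4'-tetra-O-benzylluteolin
Conditions: NIS (1.05 equiv), CF3CO2H (0.3 equiv), CH2Cl2–MeCN, 0 °C to rt, dark
Reagents that add atoms: N-iodosuccinimide, O=C1CCC(=O)N1I
Why: Electrophilic aromatic iodination; in fully O-alkylated 5,7-dioxygenated flavones the phloroglucinol-type ring is the most nucleophilic one and reacts at C8, next to the tied-back ring oxygen, rather than at C6, which is squeezed between two benzyloxy groups.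

Step 3
Reactants: 4 3-bromo-4,5-dihydroxybenzaldehyde
Product: 5 3-bromo-4,5-bis(methoxymethoxy)benzaldehyde
Conditions: MOMCl (3 equiv), iPr2NEt (4 equiv), CH2Cl2, 0 °C to rt
Reagents that add atoms: chloromethyl methyl ether, COCCl
Why: O-alkylation of both phenols gives base-stable MOM acetals that survive the two palladium steps and can later be removed without touching benzyl ethers.

Step 4
Reactants: 5 3-bromo-4,5-bis(methoxymethoxy)benzaldehyde
Product: 6 3,4-bis(methoxymethoxy)-5-(4,4,5,5-tetramethyl-1,3,2-dioxaborolan-2-yl)benzaldehyde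
Conditions: B2pin2 (1.2 equiv), PdCl2(dppf) (3 mol%), KOAc (3 equiv), 1,4-dioxane, 90 °C
Reagents that add atoms: bis(pinacolato)diboron, CC1(C)OB(OC1(C)C)B1OC(C)(C)C(C)(C)O1
Why: Miyaura borylation tolerates the aldehyde and the acetals; boron is placed on this partner because a boronate at C8 of the flavone, with two ortho oxygens, would protodeboronate easily.

Step 5
Reactants: 3 8-iodo-5,7,3',4'-tetra-O-benzylluteolin; 6 3,4-bis(methoxymethoxy)-5-(4,4,5,5-tetramethyl-1,3,2-dioxaborolan-2-yl)benzaldehyde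
Product: 7 3,4-bis(methoxymethoxy)-5-(tetra-O-benzylluteolin-8-yl)benzaldehyde
Conditions: Pd(OAc)2 (5 mol%), SPhos (10 mol%), K3PO4 (3 equiv), toluene–H2O (10:1), 90 °C
Reagents that add atoms: none
Why: Suzuki–Miyaura coupling; the bulky, electron-rich biaryl phosphine supports oxidative addition to the hindered, electron-rich iodide and reductive elimination to the tri-ortho-substituted C5'–C8'' biaryl.

Step 6
Reactants: 7 3,4-bis(methoxymethoxy)-5-(tetra-O-benzylluteolin-8-yl)benzaldehyde
Product: 8 3,4-dihydroxy-5-(tetra-O-benzylluteolin-8-yl)benzaldehyde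
Conditions: HCl (1 M) in MeOH–THF (1:1), 40 °C; aqueous work-up
Reagents that add atoms: none
Why: Acid-catalysed acetal exchange removes only the MOM groups; the aryl benzyl ethers and the flavone are inert at this acidity, and any dimethyl acetal of the aldehyde reverts in the aqueous work-up.

Step 7
Reactants: 8 3,4-dihydroxy-5-(tetra-O-benzylluteolin-8-yl)benzaldehyde
Product: 9 3,4-bis(benzyloxycarbonyloxy)-5-(tetra-O-benzylluteolin-8-yl)benzaldehyde
Conditions: CbzCl (3 equiv), Et3N (4 equiv), DMAP (0.1 equiv), CH2Cl2, 0 °C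
Reagents that add atoms: benzyl chloroformate, O=C(Cl)OCc1ccccc1
Why: DMAP-catalysed O-acylation with excess chloroformate caps both catechol oxygens as aryl benzyl carbonates, which turns two strong donors on ring B into weakly withdrawing groups at the robust aldehyde stage, before any benzylic C–O stereocentre exists.

Step 8
Reactants: 9 3,4-bis(benzyloxycarbonyloxy)-5-(tetra-O-benzylluteolin-8-yl)benzaldehyde; 10 tert-butyl diazoacetate
Product: 11 tert-butyl 3-[3,4-bis(benzyloxycarbonyloxy)-5-(tetra-O-benzylluteolin-8-yl)phenyl]-3-oxopropanoate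
Conditions: SnCl2 (0.3 equiv), CH2Cl2, rt, slow addition of 10 (1.5 equiv)
Reagents that add atoms: none
Why: Roskamp reaction; the Lewis acid promotes addition of the diazo ester to the aldehyde, a 1,2-hydride shift with loss of N2 follows, the electron-poor ring B has a low migratory aptitude so hydride shift should win over aryl shift, and no base is present that could attack the carbonates.

Step 9
Reactants: 11 tert-butyl 3-[3,4-bis(benzyloxycarbonyloxy)-5-(tetra-O-benzylluteolin-8-yl)phenyl]-3-oxopropanoate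
Product: 12 tert-butyl (3R)-3-[3,4-bis(benzyloxycarbonyloxy)-5-(tetra-O-benzylluteolin-8-yl)phenyl]-3-hydroxypropanoate
Conditions: RuCl[(R,R)-TsDPEN](p-cymene) (2 mol%), HCO2H–Et3N (5:2), CH2Cl2, 30 °C
Reagents that add atoms: none
Why: Noyori–Ikariya asymmetric transfer hydrogenation of an aryl ketone; the outer-sphere Ru–H/N–H transfer, with the aryl group held against the cymene ligand, delivers hydride to the Si face with the (R,R) catalyst and should give the R carbinol, and the alcohol-free medium leaves the aryl carbonates, benzyl ethers and flavone C=C untouched, unlike pressure hydrogenation in hot alcohols.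

Step 10
Reactants: 12 tert-butyl (3R)-3-[3,4-bis(benzyloxycarbonyloxy)-5-(tetra-O-benzylluteolin-8-yl)phenyl]-3-hydroxypropanoate; 13 3,5-bis(benzyloxy)phenol
Product: 14 tert-butyl (3S)-3-[3,4-bis(benzyloxycarbonyloxy)-5-(tetra-O-benzylluteolin-8-yl)phenyl]-3-[3,5-bis(benzyloxy)phenoxy]propanoate
Conditions: PPh3 (1.5 equiv), DIAD (1.5 equiv, slow addition), toluene, 0 °C to rt
Reagents that add atoms: none
Why: Mitsunobu etherification; the phenoxide displaces the alkoxyphosphonium group by SN2 with clean inversion (R to S), and the electron-poor ring B together with the non-polar solvent disfavours the ionising pathway that would scramble the centre.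

Step 11
Reactants: 14 tert-butyl (3S)-3-[3,4-bis(benzyloxycarbonyloxy)-5-(tetra-O-benzylluteolin-8-yl)phenyl]-3-[3,5-bis(benzyloxy)phenoxy]propanoate
Product: 16 (3S)-3-[3,4-bis(benzyloxycarbonyloxy)-5-(tetra-O-benzylluteolin-8-yl)phenyl]-3-[3,5-bis(benzyloxy)phenoxy]propanoic acid, via trimethylsilyl ester 15 (not isolated)
Conditions: TMSOTf (4 equiv), 2,6-lutidine (6 equiv), CH2Cl2, 0 °C; then aqueous citric acid
Reagents that add atoms: trimethylsilyl triflate, C[Si](C)(C)OS(=O)(=O)C(F)(F)F (its silyl group is held only by 15)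
Why: Silyl-triflate-mediated dealkylation of a tert-butyl ester; the tert-butyl group leaves as isobutene under lutidine buffering and the silyl ester hydrolyses on mild work-up, which spares the aryl carbonates, avoids the E1cB loss of the β-aryloxy group that saponification would invite, and keeps free protic acid away from the benzylic ether.

Step 12
Reactants: 16 (3S)-3-[3,4-bis(benzyloxycarbonyloxy)-5-(tetra-O-benzylluteolin-8-yl)phenyl]-3-[3,5-bis(benzyloxy)phenoxy]propanoic acid
Product: 18 (2S)-5,7-bis(benzyloxy)-2-[3,4-bis(benzyloxycarbonyloxy)-5-(tetra-O-benzylluteolin-8-yl)phenyl]chroman-4-one, via mixed trifluoroacetic anhydride 17 (not isolated)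
Conditions: (CF3CO)2O (2.5 equiv), CH2Cl2 (0.02 M), 0 °C; cold pH 7 phosphate buffer
Reagents that add atoms: trifluoroacetic anhydride, O=C(OC(=O)C(F)(F)F)C(F)(F)F (its acyl group is held only by 17)
Why: The anhydride converts acid 16 into the acyl trifluoroacetate 17, whose alkanoyl carbonyl is attacked by the ring A carbon that lies ortho to O1 and para to a benzyloxy group, and proton loss from the Wheland intermediate gives the aryl ketone C4=O. This is the classical intramolecular Friedel–Crafts cycloacylation of 3-aryloxypropanoic acids to chroman-4-ones, run without a metal Lewis acid because a phloroglucinol triether is nucleophilic enough for an acyl trifluoroacetate at 0 °C. Ring C closes in a 6-exo-trig mode, the arene carbon adding to the exocyclic C=O of the tethered acyl group, and only C4–C4a is formed. No stereocentre is created: C2 was set in steps 9 and 10, none of its four bonds takes part, and the S descriptor is carried over. Regioselectivity needs no control because the two ortho carbons of the 3,5-bis(benzyloxy)phenoxy ring are related by symmetry, and closure onto ring B to a five-membered indanone is shut off by the far lower nucleophilicity of that bis-carbonate ring. Configurational integrity rests on the two ring B carbonates, which should make a cation at C2 no better stabilised than in an unsubstituted benzylic system, and on the low acidity of dilute CF3CO2H in CH2Cl2, so that heterolysis of C2–O1 should not compete; this is to be verified by chiral HPLC against racemic material.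

Step 13
Reactants: 18 (2S)-5,7-bis(benzyloxy)-2-[3,4-bis(benzyloxycarbonyloxy)-5-(tetra-O-benzylluteolin-8-yl)phenyl]chroman-4-one
Product: 19 target CNP0224656.1, (2S)-5,7-dihydroxy-2-[3,4-dihydroxy-5-(luteolin-8-yl)phenyl]chroman-4-one
Conditions: H2 (1 atm), 10% Pd/C, THF–EtOH (1:1), AcOH (1% v/v), rt
Reagents that add atoms: none
Why: Global catalytic hydrogenolysis cleaves the six benzyl ethers and the two benzyl carbonates (the carbonic half esters lose CO2) in one slightly acidic operation, so the free 4'-hydroxyflavanone never meets base or strong acid that could open ring C and racemise C2, while the flavone C=C and both vinylogous carbonyl groups resist these mild conditions.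

**Compound list**
1 | luteolin | O=c1cc(-c2ccc(O)c(O)c2)oc2cc(O)cc(O)c12 | starting material
2 | 5,7,3',4'-tetra-O-benzylluteolin | O=c1cc(-c2ccc(OCc9ccccc9)c(OCc9ccccc9)c2)oc2cc(OCc9ccccc9)cc(OCc9ccccc9)c12 | intermediate
3 | 8-iodo-5,7,3',4'-tetra-O-benzylluteolin | O=c1cc(-c2ccc(OCc9ccccc9)c(OCc9ccccc9)c2)oc2c(I)c(OCc9ccccc9)cc(OCc9ccccc9)c12 | intermediate
4 | 3-bromo-4,5-dihydroxybenzaldehyde | O=Cc1cc(O)c(O)c(Br)c1 | starting material
5 | 3-bromo-4,5-bis(methoxymethoxy)benzaldehyde | O=Cc1cc(OCOC)c(OCOC)c(Br)c1 | intermediate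
6 | 3,4-bis(methoxymethoxy)-5-(4,4,5,5-tetramethyl-1,3,2-dioxaborolan-2-yl)benzaldehyde | O=Cc1cc(OCOC)c(OCOC)c(B2OC(C)(C)C(C)(C)O2)c1 | intermediate
7 | 3,4-bis(methoxymethoxy)-5-(tetra-O-benzylluteolin-8-yl)benzaldehyde | O=Cc2cc(OCOC)c(OCOC)c(-c3c(OCc9ccccc9)cc(OCc9ccccc9)c4c(=O)cc(-c5ccc(OCc9ccccc9)c(OCc9ccccc9)c5)oc34)c2 | intermediate
8 | 3,4-dihydroxy-5-(tetra-O-benzylluteolin-8-yl)benzaldehyde | O=Cc2cc(O)c(O)c(-c3c(OCc9ccccc9)cc(OCc9ccccc9)c4c(=O)cc(-c5ccc(OCc9ccccc9)c(OCc9ccccc9)c5)oc34)c2 | intermediate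
9 | 3,4-bis(benzyloxycarbonyloxy)-5-(tetra-O-benzylluteolin-8-yl)benzaldehyde | O=Cc2cc(OC(=O)OCc9ccccc9)c(OC(=O)OCc9ccccc9)c(-c3c(OCc9ccccc9)cc(OCc9ccccc9)c4c(=O)cc(-c5ccc(OCc9ccccc9)c(OCc9ccccc9)c5)oc34)c2 | intermediate
10 | tert-butyl diazoacetate | CC(C)(C)OC(=O)C=[N+]=[N-] | starting material
11 | tert-butyl 3-[3,4-bis(benzyloxycarbonyloxy)-5-(tetra-O-benzylluteolin-8-yl)phenyl]-3-oxopropanoate | CC(C)(C)OC(=O)CC(=O)c2cc(OC(=O)OCc9ccccc9)c(OC(=O)OCc9ccccc9)c(-c3c(OCc9ccccc9)cc(OCc9ccccc9)c4c(=O)cc(-c5ccc(OCc9ccccc9)c(OCc9ccccc9)c5)oc34)c2 | intermediate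
12 | tert-butyl (3R)-3-[3,4-bis(benzyloxycarbonyloxy)-5-(tetra-O-benzylluteolin-8-yl)phenyl]-3-hydroxypropanoate | CC(C)(C)OC(=O)C[C@H](c2cc(OC(=O)OCc9ccccc9)c(OC(=O)OCc9ccccc9)c(-c3c(OCc9ccccc9)cc(OCc9ccccc9)c4c(=O)cc(-c5ccc(OCc9ccccc9)c(OCc9ccccc9)c5)oc34)c2)O | intermediate
13 | 3,5-bis(benzyloxy)phenol | Oc1cc(OCc2ccccc2)cc(OCc2ccccc2)c1 | starting material
14 | tert-butyl (3S)-3-[3,4-bis(benzyloxycarbonyloxy)-5-(tetra-O-benzylluteolin-8-yl)phenyl]-3-[3,5-bis(benzyloxy)phenoxy]propanoate | CC(C)(C)OC(=O)C[C@@H](c2cc(OC(=O)OCc9ccccc9)c(OC(=O)OCc9ccccc9)c(-c3c(OCc9ccccc9)cc(OCc9ccccc9)c4c(=O)cc(-c5ccc(OCc9ccccc9)c(OCc9ccccc9)c5)oc34)c2)Oc1cc(OCc9ccccc9)cc(OCc9ccccc9)c1 | intermediate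
15 | trimethylsilyl (3S)-3-[3,4-bis(benzyloxycarbonyloxy)-5-(tetra-O-benzylluteolin-8-yl)phenyl]-3-[3,5-bis(benzyloxy)phenoxy]propanoate | C[Si](C)(C)OC(=O)C[C@@H](c2cc(OC(=O)OCc9ccccc9)c(OC(=O)OCc9ccccc9)c(-c3c(OCc9ccccc9)cc(OCc9ccccc9)c4c(=O)cc(-c5ccc(OCc9ccccc9)c(OCc9ccccc9)c5)oc34)c2)Oc1cc(OCc9ccccc9)cc(OCc9ccccc9)c1 | intermediate
16 | (3S)-3-[3,4-bis(benzyloxycarbonyloxy)-5-(tetra-O-benzylluteolin-8-yl)phenyl]-3-[3,5-bis(benzyloxy)phenoxy]propanoic acid | OC(=O)C[C@@H](c2cc(OC(=O)OCc9ccccc9)c(OC(=O)OCc9ccccc9)c(-c3c(OCc9ccccc9)cc(OCc9ccccc9)c4c(=O)cc(-c5ccc(OCc9ccccc9)c(OCc9ccccc9)c5)oc34)c2)Oc1cc(OCc9ccccc9)cc(OCc9ccccc9)c1 | intermediate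
17 | mixed anhydride of acid 16 and trifluoroacetic acid, (3S) | O=C(OC(=O)C[C@@H](c2cc(OC(=O)OCc9ccccc9)c(OC(=O)OCc9ccccc9)c(-c3c(OCc9ccccc9)cc(OCc9ccccc9)c4c(=O)cc(-c5ccc(OCc9ccccc9)c(OCc9ccccc9)c5)oc34)c2)Oc1cc(OCc9ccccc9)cc(OCc9ccccc9)c1)C(F)(F)F | intermediate
18 | (2S)-5,7-bis(benzyloxy)-2-[3,4-bis(benzyloxycarbonyloxy)-5-(tetra-O-benzylluteolin-8-yl)phenyl]chroman-4-one | O=C1C[C@@H](c2cc(OC(=O)OCc9ccccc9)c(OC(=O)OCc9ccccc9)c(-c3c(OCc9ccccc9)cc(OCc9ccccc9)c4c(=O)cc(-c5ccc(OCc9ccccc9)c(OCc9ccccc9)c5)oc34)c2)Oc2cc(OCc9ccccc9)cc(OCc9ccccc9)c21 | intermediate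
19 | CNP0224656.1, (2S)-5,7-dihydroxy-2-[3,4-dihydroxy-5-(luteolin-8-yl)phenyl]chroman-4-one | O=C1C[C@@H](c2cc(O)c(O)c(-c3c(O)cc(O)c4c(=O)cc(-c5ccc(O)c(O)c5)oc34)c2)Oc2cc(O)cc(O)c21 | target

**Step count**
- Total step count: 13.
- Longest linear sequence: 11 steps (steps 1, 2 and 5 to 13, or equally steps 3, 4 and 5 to 13).

**Steps most likely to fail**

Step 12 (key step).
- What may go wrong: acid-induced heterolysis of the C2–O1 bond, or β-elimination of the aryloxy group from the activated acyl species. Either would erode the configuration at C2. Intermolecular trifluoroacetylation of ring A could also run ahead of ring closure.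
- Fallback: ring C is closed from the other end, by forming O1–C2 in a catalytic asymmetric oxa-Michael addition. The fallback sets out from aldehyde 9. Commercial 1-[2,4-bis(benzyloxy)-6-hydroxyphenyl]ethanone F1 is C-acylated (LiN(SiMe3)2, Boc2O, THF, −78 °C) to tert-butyl 3-[2,4-bis(benzyloxy)-6-hydroxyphenyl]-3-oxopropanoate F2. Knoevenagel condensation of F2 with 9 (catalytic piperidinium acetate, toluene, 4 Å sieves, rt) should give the alkylidene β-keto ester F3. A cinchona-alkaloid thiourea (the pseudo-enantiomer that leads to 2S; toluene, −25 °C) then closes the ring to tert-butyl (2S)-4-oxochroman-3-carboxylate F4. Treatment with TsOH in toluene at 80 °C removes the tert-butyl group and CO2. The fallback returns to the route at 18 and bypasses steps 8 to 12.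

Step 10.
- What may go wrong: β-elimination of the activated alcohol, driven by the acidic hydrogens next to the ester. Partial leakage into an ionising pathway with loss of enantiopurity is also possible, as is transfer of a carbonate acyl group from ring B to the phenoxide.
- Fallback: the ester is replaced by a vinyl group as a latent carboxyl, so that no acidic hydrogens flank the carbinol. The fallback sets out from 9. Keck allylation (allyltributylstannane, (R)-BINOL and Ti(OiPr)4, 10 mol% each, 4 Å sieves, CH2Cl2, −20 °C) should give the (1R)-homoallylic alcohol F5. Mitsunobu reaction with 13 (PPh3, DIAD, toluene, 0 °C) inverts it to the (S)-homoallylic aryl ether F6. Lemieux–Johnson cleavage (catalytic OsO4, NaIO4, 2,6-lutidine, dioxane–H2O) gives the (3S)-3-aryl-3-aryloxypropanal F7, which is used crude. Pinnick oxidation (NaClO2, NaH2PO4, 2-methyl-2-butene, tBuOH–H2O) returns to the route at acid 16 and bypasses steps 8, 9 and 11.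

Step 8.
- What may go wrong: binding of SnCl2 to the basic flavone carbonyl could stall the reaction. Aryl migration could occur in place of the hydride shift.
- Fallback: the β-keto ester is built by acylation of a malonate half ester instead of diazo homologation. The fallback sets out from 9. Pinnick oxidation gives the benzoic acid F8. Treatment with (COCl)2 and catalytic DMF in CH2Cl2 gives the acid chloride F9. Decarboxylative C-acylation of KO2CCH2CO2tBu (MgCl2, Et3N, MeCN, 0 °C to rt) returns to the route at 11.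

**Further compounds**
F1 | step 12 | 1-[2,4-bis(benzyloxy)-6-hydroxyphenyl]ethanone | CC(=O)c1c(O)cc(OCc9ccccc9)cc1OCc9ccccc9
F2 | step 12 | tert-butyl 3-[2,4-bis(benzyloxy)-6-hydroxyphenyl]-3-oxopropanoate | CC(C)(C)OC(=O)CC(=O)c1c(O)cc(OCc9ccccc9)cc1OCc9ccccc9
F3 | step 12 | tert-butyl 2-[2,4-bis(benzyloxy)-6-hydroxybenzoyl]-3-[3,4-bis(benzyloxycarbonyloxy)-5-(tetra-O-benzylluteolin-8-yl)phenyl]prop-2-enoate (alkene geometry not fixed) | CC(C)(C)OC(=O)C(=Cc2cc(OC(=O)OCc9ccccc9)c(OC(=O)OCc9ccccc9)c(-c3c(OCc9ccccc9)cc(OCc9ccccc9)c4c(=O)cc(-c5ccc(OCc9ccccc9)c(OCc9ccccc9)c5)oc34)c2)C(=O)c1c(O)cc(OCc9ccccc9)cc1OCc9ccccc9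
F4 | step 12 | tert-butyl (2S)-5,7-bis(benzyloxy)-2-[3,4-bis(benzyloxycarbonyloxy)-5-(tetra-O-benzylluteolin-8-yl)phenyl]-4-oxochroman-3-carboxylate (C3 epimerisable, not fixed) | O=C1C(C(=O)OC(C)(C)C)[C@@H](c2cc(OC(=O)OCc9ccccc9)c(OC(=O)OCc9ccccc9)c(-c3c(OCc9ccccc9)cc(OCc9ccccc9)c4c(=O)cc(-c5ccc(OCc9ccccc9)c(OCc9ccccc9)c5)oc34)c2)Oc2cc(OCc9ccccc9)cc(OCc9ccccc9)c21
F5 | step 10 | (1R)-1-[3,4-bis(benzyloxycarbonyloxy)-5-(tetra-O-benzylluteolin-8-yl)phenyl]but-3-en-1-ol | C=CC[C@H](c2cc(OC(=O)OCc9ccccc9)c(OC(=O)OCc9ccccc9)c(-c3c(OCc9ccccc9)cc(OCc9ccccc9)c4c(=O)cc(-c5ccc(OCc9ccccc9)c(OCc9ccccc9)c5)oc34)c2)O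
F6 | step 10 | (1S)-1-[3,4-bis(benzyloxycarbonyloxy)-5-(tetra-O-benzylluteolin-8-yl)phenyl]but-3-enyl 3,5-bis(benzyloxy)phenyl ether | C=CC[C@@H](c2cc(OC(=O)OCc9ccccc9)c(OC(=O)OCc9ccccc9)c(-c3c(OCc9ccccc9)cc(OCc9ccccc9)c4c(=O)cc(-c5ccc(OCc9ccccc9)c(OCc9ccccc9)c5)oc34)c2)Oc1cc(OCc9ccccc9)cc(OCc9ccccc9)c1
F7 | step 10 | (3S)-3-[3,4-bis(benzyloxycarbonyloxy)-5-(tetra-O-benzylluteolin-8-yl)phenyl]-3-[3,5-bis(benzyloxy)phenoxy]propanal | O=CC[C@@H](c2cc(OC(=O)OCc9ccccc9)c(OC(=O)OCc9ccccc9)c(-c3c(OCc9ccccc9)cc(OCc9ccccc9)c4c(=O)cc(-c5ccc(OCc9ccccc9)c(OCc9ccccc9)c5)oc34)c2)Oc1cc(OCc9ccccc9)cc(OCc9ccccc9)c1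
F8 | step 8 | 3,4-bis(benzyloxycarbonyloxy)-5-(tetra-O-benzylluteolin-8-yl)benzoic acid | OC(=O)c2cc(OC(=O)OCc9ccccc9)c(OC(=O)OCc9ccccc9)c(-c3c(OCc9ccccc9)cc(OCc9ccccc9)c4c(=O)cc(-c5ccc(OCc9ccccc9)c(OCc9ccccc9)c5)oc34)c2
F9 | step 8 | 3,4-bis(benzyloxycarbonyloxy)-5-(tetra-O-benzylluteolin-8-yl)benzoyl chloride | ClC(=O)c2cc(OC(=O)OCc9ccccc9)c(OC(=O)OCc9ccccc9)c(-c3c(OCc9ccccc9)cc(OCc9ccccc9)c4c(=O)cc(-c5ccc(OCc9ccccc9)c(OCc9ccccc9)c5)oc34)c2
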